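**Retrosynthetic overview**

1. Ring C of the (2S)-flavanone is opened across C3–C4 and O1–C2. This gives the achiral hexaphenolic aldehyde 10 and tert-butyl phenylpropiolate 13, whose ester on the future C3 is a traceless activating group.
2. Enabling feature: on ring A the formyl-bearing carbon (future C4a) sits between two hydroxyls (future O1 and 5-OH), and C6 and C8 carry the same arm. Aldehyde 10 therefore has a mirror plane through C4, C4a, C7 and the methoxy group, so either hydroxyl closes ring C to the same product. The O–C8a–C4a–C4 hydroxy aldehyde unit also chelates rhodium for C–H insertion.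
3. Aldehyde 10 comes from 2,6-dihydroxy-4-methoxybenzaldehyde 7 by twofold ortho-quinone methide benzylation (biomimetic) at its only two free ring carbons with arm alcohol 5.
4. Arm alcohol 5 comes from a benzyl–aryl Suzuki coupling, demethylation and reduction; 7 from mono-methylation of triol 6; 13 from phenylacetylene and Boc2O.
5. Ring order: ring A, ring B and the four arm rings are bought as benzenes; ring C is the only ring made, in the last step.

Key step: step 7

Assumption: the quinidine-derived thiourea is taken to give the 2S series; if the sense of induction proves the reverse, the quinine-derived pseudo-enantiomer is used in the same way.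

**Route**

Step 1
Reactants: 1 (3-formyl-4-methoxyphenyl)boronic acid; 2 2-methoxybenzyl chloride
Product: 3 2-methoxy-5-(2-methoxybenzyl)benzaldehyde
Conditions: Pd(PPh3)4 (3 mol %), K2CO3, DME/H2O, 85 °C
Reagents that add atoms: none
Why: Suzuki–Miyaura coupling of a benzylic chloride with an arylboronic acid; zerovalent palladium inserts into the benzylic C–Cl bond, which has no β-hydrogen, and the aldehyde is tolerated.

Step 2
Reactants: 3 2-methoxy-5-(2-methoxybenzyl)benzaldehyde
Product: 4 2-hydroxy-5-(2-hydroxybenzyl)benzaldehyde
Conditions: BBr3 (3 equiv), CH2Cl2, −78 °C to rt; H2O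
Reagents that add atoms: none
Why: Lewis-acid ether cleavage with BBr3 should remove both aryl methyl groups, while the aldehyde and the diarylmethane survive and the aryl borates are hydrolysed on work-up.

Step 3
Reactants: 4 2-hydroxy-5-(2-hydroxybenzyl)benzaldehyde
Product: 5 4-(2-hydroxybenzyl)-2-(hydroxymethyl)phenol
Conditions: NaBH4, MeOH, 0 °C
Reagents that add atoms: none
Why: Borohydride reduction of the aryl aldehyde should give the salicyl alcohol cleanly, with nothing else reducible present.

Step 4
Reactants: 6 2,4,6-trihydroxybenzaldehyde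
Product: 7 2,6-dihydroxy-4-methoxybenzaldehyde
Conditions: Me2SO4 (1.0 equiv), K2CO3 (1.0 equiv), acetone, 0 °C to rt
Reagents that add atoms: dimethyl sulfate, COS(=O)(=O)OC
Why: Williamson mono-O-methylation; the 4-hydroxyl (para to the formyl group, not hydrogen-bonded to it) is the most acidic and most accessible, so one equivalent of base and a hard methylating agent should react there.

Step 5
Reactants: 7 2,6-dihydroxy-4-methoxybenzaldehyde; 5 4-(2-hydroxybenzyl)-2-(hydroxymethyl)phenol
Product: 10 2,6-dihydroxy-4-methoxy-3,5-bis[2-hydroxy-5-(2-hydroxybenzyl)benzyl]benzaldehyde, via ortho-quinone methide 8 (not isolated), via mono-benzylated aldehyde 9 (not isolated)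
Conditions: ZnCl2 (anhydrous), 1,4-dioxane, 100 °C; 5 (2.3 equiv) added in portions
Reagents that add atoms: none
Why: ZnCl2-promoted loss of water from the salicyl alcohol gives an ortho-quinone methide, which the phloroglucinol-type ring (far more nucleophilic than the monophenol rings of the arm) should capture by Friedel–Crafts-type C-alkylation at C3 and then C5, its only free positions; this mirrors the presumed biosynthetic benzylation.

Step 6
Reactants: 11 phenylacetylene
Product: 13 tert-butyl 3-phenylprop-2-ynoate, via lithium phenylacetylide 12 (not isolated)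
Conditions: n-BuLi, THF, −78 °C; then Boc2O, −78 °C to rt
Reagents that add atoms: di-tert-butyl dicarbonate, CC(C)(C)OC(=O)OC(=O)OC(C)(C)C
Why: Deprotonation of the terminal alkyne and alkoxycarbonylation of the acetylide with Boc2O is a standard way to tert-butyl alkynoates.

Step 7
Reactants: 10 2,6-dihydroxy-4-methoxy-3,5-bis[2-hydroxy-5-(2-hydroxybenzyl)benzyl]benzaldehyde; 13 tert-butyl 3-phenylprop-2-ynoate
Product: 16 5''-(2''''-hydroxybenzyl)uvarinol, via alkylidene keto ester 14 (not isolated), via flavanone-3-carboxylate 15 (not isolated)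
Conditions: [Rh(cod)OMe]2 (2.5 mol %), Fe(C5H4PPh2)2 (dppf, 5 mol %), ClCH2CH2Cl, 60 °C; then toluene, 3,5-bis(trifluoromethyl)phenyl thiourea of 9-amino-9-deoxy-epi-quinidine (20 mol %), −25 °C; then TsOH·H2O (1 equiv), 80 °C
Reagents that add atoms: none
Why: A monovalent rhodium phenoxide at one of the two equivalent ortho hydroxyls of 10 inserts into the formyl C–H bond, the acyl rhodium hydride adds syn across ynoate 13 with hydride going to the phenyl-bearing carbon (β to the ester), and reductive elimination forms the C3–C4 bond to give 14 without added base; the closest known reaction type is the rhodium-catalysed hydroacylation of internal alkynes by salicylaldehydes. The cinchona thiourea then holds the β-keto ester by hydrogen bonds while its quinuclidine nitrogen deprotonates the phenol, which closes ring C by a 6-endo-trig oxa-Michael addition that forms the O1–C2 bond, the known enantioselective cyclisation of alkylidene β-keto esters to flavanones. The C2 stereocentre should be set in this closure by the catalyst alone, since 10 and 14 are achiral, and the C3 centre of 15 is of no consequence. TsOH then cleaves the tert-butyl ester and the β-keto acid loses CO2, so the activating group leaves in the same flask and C2 is no longer β to an acidifying ester. The step needs regioselective hydrometalation (ester and phenyl both direct hydride to the same carbon), no choice between the two hydroxyls (the mirror plane of 10 makes them equivalent) and face selectivity at C2 (catalyst control, protected by base-free rhodium conditions and low temperature so that 14 does not close beforehand).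

**Compound list**

1 | (3-formyl-4-methoxyphenyl)boronic acid | COc1ccc(B(O)O)cc1C=O | starting material
2 | 2-methoxybenzyl chloride | COc1ccccc1CCl | starting material
3 | 2-methoxy-5-(2-methoxybenzyl)benzaldehyde | COc1ccc(Cc2ccccc2OC)cc1C=O | intermediate
4 | 2-hydroxy-5-(2-hydroxybenzyl)benzaldehyde | O=Cc1cc(Cc2ccccc2O)ccc1O | intermediate
5 | 4-(2-hydroxybenzyl)-2-(hydroxymethyl)phenol | OCc1cc(Cc2ccccc2O)ccc1O | intermediate
6 | 2,4,6-trihydroxybenzaldehyde | O=Cc1c(O)cc(O)cc1O | starting material
7 | 2,6-dihydroxy-4-methoxybenzaldehyde | COc1cc(O)c(C=O)c(O)c1 | intermediate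
8 | 4-(2-hydroxybenzyl)-6-methylidenecyclohexa-2,4-dien-1-one (ortho-quinone methide of 5) | C=C1C=C(Cc2ccccc2O)C=CC1=O | intermediate
9 | 2,6-dihydroxy-3-[2-hydroxy-5-(2-hydroxybenzyl)benzyl]-4-methoxybenzaldehyde | COc1cc(O)c(C=O)c(O)c1Cc1cc(Cc2ccccc2O)ccc1O | intermediate
10 | 2,6-dihydroxy-4-methoxy-3,5-bis[2-hydroxy-5-(2-hydroxybenzyl)benzyl]benzaldehyde (achiral, mirror-symmetric) | COc1c(Cc2cc(Cc3ccccc3O)ccc2O)c(O)c(C=O)c(O)c1Cc1cc(Cc2ccccc2O)ccc1O | intermediate
11 | phenylacetylene | C#Cc1ccccc1 | starting material
12 | lithium phenylacetylide | [Li]C#Cc1ccccc1 | intermediate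
13 | tert-butyl 3-phenylprop-2-ynoate | CC(C)(C)OC(=O)C#Cc1ccccc1 | intermediate
14 | tert-butyl (2Z)-2-{2,6-dihydroxy-4-methoxy-3,5-bis[2-hydroxy-5-(2-hydroxybenzyl)benzyl]benzoyl}-3-phenylprop-2-enoate (aroyl cis to the vinyl hydrogen) | COc1c(Cc2cc(Cc3ccccc3O)ccc2O)c(O)c(C(=O)/C(C(=O)OC(C)(C)C)=C/c2ccccc2)c(O)c1Cc1cc(Cc2ccccc2O)ccc1O | intermediate
15 | tert-butyl (2S,3R)-5-hydroxy-7-methoxy-4-oxo-2-phenyl-6,8-bis[2-hydroxy-5-(2-hydroxybenzyl)benzyl]chromane-3-carboxylate (2,3-trans; C3 epimerisable) | COc1c(Cc2cc(Cc3ccccc3O)ccc2O)c(O)c2c(c1Cc1cc(Cc3ccccc3O)ccc1O)O[C@H](c1ccccc1)[C@@H](C(=O)OC(C)(C)C)C2=O | intermediate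
16 | 5''-(2''''-hydroxybenzyl)uvarinol, (2S)-5-hydroxy-7-methoxy-2-phenyl-6,8-bis[2-hydroxy-5-(2-hydroxybenzyl)benzyl]chroman-4-one | COc1c(Cc2cc(Cc3ccccc3O)ccc2O)c(O)c2c(c1Cc1cc(Cc3ccccc3O)ccc1O)O[C@H](c1ccccc1)CC2=O | target

**Step count and risks**

Total steps: 7. Longest linear sequence: 5 (steps 1, 2, 3, 5, 7).

Steps most likely to fail:

Step 7. The alkylidene keto ester may close ring C on its own before the chiral catalyst is present, or the thiourea may discriminate poorly between the faces of a phenol flanked by a bulky arm; either erodes enantiomeric purity. Hydrometalation could also leak to the other regiochemistry. Fallback: set out again from 10 and 13. Run the hydroacylation as before to 14, close the ring with CsF instead of a chiral catalyst to the racemic trans keto ester F1, and decarboxylate with TsOH to the racemic flavanone F2. Then resolve kinetically by asymmetric transfer hydrogenation with RuCl(p-cymene)(TsDPEN), using the catalyst enantiomer that reduces the (2R)-ketone faster, in HCO2H/Et3N. The (2R) enantiomer should be converted into the cis-(2R,4R)-flavan-4-ol F3 and removed by chromatography, and the unreacted (2S)-ketone is 16, where the route is rejoined.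

Step 5. The arm alcohol may condense with itself, because the free para position of its own outer phenol ring can intercept the quinone methide, and the reaction may stall after one alkylation. Fallback: set out from 7 and build the arms on ring A in two stages. ZnCl2-mediated benzylation with commercial 4-bromo-2-(hydroxymethyl)phenol, whose para position is blocked and deactivated, should give the dibromide 3,5-bis(5-bromo-2-hydroxybenzyl)-2,6-dihydroxy-4-methoxybenzaldehyde F4. The reagent [2-(benzyloxy)benzyl]zinc bromide F5 is made from commercial 2-(benzyloxy)benzyl bromide with Zn and LiCl in THF. Twofold Negishi coupling of F4 with F5 (Pd(OAc)2, 2-dicyclohexylphosphino-2',6'-dimethoxybiphenyl, excess zinc reagent to allow for the free phenols) should give the bis(benzyl ether) F6. BCl3 with pentamethylbenzene in CH2Cl2 at −78 °C then removes the two benzyl groups and returns to the route at 10.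

Step 4. Methylation may run on to di- and tri-ethers, or occur at a chelated ortho hydroxyl or at ring carbon. Fallback: set out from 6, methylate exhaustively (excess Me2SO4, K2CO3, acetone, reflux) to 2,4,6-trimethoxybenzaldehyde F7, then use chelation-controlled cleavage of the two ethers ortho to the formyl group with excess AlCl3 in chlorobenzene under heating. The para methoxy group, which cannot chelate, should remain, and the route is rejoined at 7.

**Further compounds**

F1 | step 7 | racemic trans tert-butyl 5-hydroxy-7-methoxy-4-oxo-2-phenyl-6,8-bis[2-hydroxy-5-(2-hydroxybenzyl)benzyl]chromane-3-carboxylate | COc1c(Cc2cc(Cc3ccccc3O)ccc2O)c(O)c2c(c1Cc1cc(Cc3ccccc3O)ccc1O)OC(c1ccccc1)C(C(=O)OC(C)(C)C)C2=O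
F2 | step 7 | racemic 5-hydroxy-7-methoxy-2-phenyl-6,8-bis[2-hydroxy-5-(2-hydroxybenzyl)benzyl]chroman-4-one | COc1c(Cc2cc(Cc3ccccc3O)ccc2O)c(O)c2c(c1Cc1cc(Cc3ccccc3O)ccc1O)OC(c1ccccc1)CC2=O
F3 | step 7 | (2R,4R)-7-methoxy-2-phenyl-6,8-bis[2-hydroxy-5-(2-hydroxybenzyl)benzyl]chromane-4,5-diol (2,4-cis) | COc1c(Cc2cc(Cc3ccccc3O)ccc2O)c(O)c2c(c1Cc1cc(Cc3ccccc3O)ccc1O)O[C@@H](c1ccccc1)C[C@H]2O
F4 | step 5 | 3,5-bis(5-bromo-2-hydroxybenzyl)-2,6-dihydroxy-4-methoxybenzaldehyde | COc1c(Cc2cc(Br)ccc2O)c(O)c(C=O)c(O)c1Cc1cc(Br)ccc1O
F5 | step 5 | [2-(benzyloxy)benzyl]zinc bromide | Br[Zn]Cc1ccccc1OCc1ccccc1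
F6 | step 5 | 3,5-bis{5-[2-(benzyloxy)benzyl]-2-hydroxybenzyl}-2,6-dihydroxy-4-methoxybenzaldehyde | COc1c(Cc2cc(Cc3ccccc3OCc3ccccc3)ccc2O)c(O)c(C=O)c(O)c1Cc1cc(Cc2ccccc2OCc2ccccc2)ccc1O
F7 | step 4 | 2,4,6-trimethoxybenzaldehyde | COc1cc(OC)c(C=O)c(OC)c1
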